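The C1–C9 chain is disconnected between C2 (α to the ketone) and C3, and this bond is made redox-neutrally by iridium-catalysed hydrogen-borrowing alkylation. Commercial 2',6'-dimethoxyacetophenone supplies C1–C2, and the unprotected 4-(7-hydroxyheptyl)phenol supplies C3–C9 as a latent aldehyde. In one operation the alcohol is dehydrogenated, condensed with the ketone at C2, and the resulting C2=C3 enone re-hydrogenated, with water as the only by-product. The step exploits the acidic C2 methyl of the aryl ketone and the two ortho-methoxy groups of the 2,6-dimethoxyphenyl ring, which twist the C1 carbonyl out of conjugation and shield it from hydride reduction. The alcohol partner arises in one pot from hept-6-en-1-ol and 4-iodophenol.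

Key step: step 2

Remark: the target is achiral, so no stereocentre has to be set. Compounds 6 and 7 are drawn as neutral phenols although they exist as potassium phenoxides in the flask.

Step 1
Reactants: 1 hept-6-en-1-ol; 2 4-iodophenol
Product: 4 4-(7-hydroxyheptyl)phenol, via alkylborane 3 (not isolated)
Conditions: 1, 9-BBN (0.5 M in THF, 2.2 equiv), 0 °C → rt; then 2, PdCl2(dppf)·CH2Cl2 (3 mol %), 3 M aq NaOH, THF, 65 °C; aq NH4Cl work-up
Reagents that add atoms: none
Why: Anti-Markovnikov hydroboration of the terminal alkene with 9-BBN (the second equivalent is consumed by the hydroxyl group with loss of H2) is followed by B-alkyl Suzuki–Miyaura coupling of the primary alkylborane with the aryl iodide, in which hydroxide forms the borate for transmetalation, the bidentate dppf ligand suppresses β-hydride elimination, and the phenol rides through as its phenoxide.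

Step 2
Reactants: 4 4-(7-hydroxyheptyl)phenol; 5 1-(2,6-dimethoxyphenyl)ethan-1-one (2',6'-dimethoxyacetophenone)
Product: 8 1-(2,6-dimethoxyphenyl)-9-(4-hydroxyphenyl)nonan-1-one, via 7-(4-hydroxyphenyl)heptanal 6 (not isolated), via (E)-enone 7 (not isolated)
Conditions: [Cp*IrCl2]2 (2 mol %), KOH (3 equiv), 5 (1.5 equiv), degassed t-AmOH/PhMe, 100 °C, Ar, sealed tube; then aq HCl
Reagents that add atoms: none
Why: Hydrogen-borrowing α-alkylation of an aryl methyl ketone with a primary alcohol: Cp*Ir(III) dehydrogenates the carbinol of 4 to aldehyde 6 and stores the hydrogen as Ir–H, the potassium enolate of 5 condenses through C2 with 6 to the E-enone 7 (Claisen–Schmidt-type aldol condensation), and Ir–H returns the hydrogen by conjugate reduction of C2=C3 to give 8 with water as the only by-product. The closest known reaction type is the Ir-catalysed alkylation of di-ortho-substituted aryl methyl ketones with aliphatic primary alcohols. No ring is closed and no stereocentre is formed; the E geometry of 7 is erased on reduction. The step needs chemoselectivity for C=C over C=O reduction and for mono- over dialkylation at C2: the two ortho-methoxy groups force the C1 carbonyl out of the ring plane, which hinders hydride delivery to C1 and a second condensation at the now more hindered C2, and 5 is used in excess over the limiting alcohol. Self-condensation of 6 should be held back because the aldehyde is present only at a low stationary concentration beside excess enolate. The phenol is carried as its potassium phenoxide, which has no carbinol hydrogen to be abstracted and sits seven carbons from the reacting terminus; the third equivalent of KOH compensates for it.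

Compound list
1 | hept-6-en-1-ol | C=CCCCCCO | starting material
2 | 4-iodophenol | Oc1ccc(I)cc1 | starting material
3 | 9-[7-(9-borabicyclo[3.3.1]nonan-9-yloxy)heptyl]-9-borabicyclo[3.3.1]nonane | B1(CCCCCCCOB2C3CCCC2CCC3)C2CCCC1CCC2 | intermediate
4 | 4-(7-hydroxyheptyl)phenol | OCCCCCCCc1ccc(O)cc1 | intermediate
5 | 1-(2,6-dimethoxyphenyl)ethan-1-one | COc1cccc(OC)c1C(C)=O | starting material
6 | 7-(4-hydroxyphenyl)heptanal | O=CCCCCCCc1ccc(O)cc1 | intermediate
7 | (E)-1-(2,6-dimethoxyphenyl)-9-(4-hydroxyphenyl)non-2-en-1-one | COc1cccc(OC)c1C(=O)/C=C/CCCCCCc1ccc(O)cc1 | intermediate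
8 | 1-(2,6-dimethoxyphenyl)-9-(4-hydroxyphenyl)nonan-1-one | COc1cccc(OC)c1C(=O)CCCCCCCCc1ccc(O)cc1 | target

Total step count: 2
Longest linear sequence: 2 steps (1 → 4 → 8)

Steps most likely to fail (the route has only two steps, so both are listed, the riskier first)

Step 2 (key step). What may go wrong: the potassium phenoxide may precipitate or bind the iridium centre and stall the dehydrogenation; the transient aliphatic aldehyde may self-condense (Guerbet-type coupling) faster than it is intercepted by the ketone enolate; or a second alkylation at C2 may compete. Fallback, setting out from 4 and coming back at 8, makes the same C2–C3 bond by classical enolate alkylation. The phenol of 4 is benzylated selectively (BnBr, K2CO3, acetone, reflux; carbonate ionises only the phenol) to 7-[4-(benzyloxy)phenyl]heptan-1-ol F1. The alcohol is converted by an Appel reaction (I2, PPh3, imidazole, CH2Cl2, 0 °C → rt) into 1-(benzyloxy)-4-(7-iodoheptyl)benzene F2. The lithium enolate of 5 (LDA, THF/DMPU, −78 °C → rt, enolate in excess) is alkylated with F2 to 9-[4-(benzyloxy)phenyl]-1-(2,6-dimethoxyphenyl)nonan-1-one F3. Hydrogenolysis of the benzyl ether (H2, Pd/C, EtOAc, rt) should then give 8, the twisted di-ortho-substituted ketone being left untouched.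

Step 1. What may go wrong: incomplete hydroboration because the free hydroxyl group consumes borane, slow oxidative addition of the electron-rich iodophenoxide, or protodeboronation and β-hydride elimination of the alkyl–palladium species before reductive elimination. Fallback, setting out from 2 and coming back at 4, builds the aryl–chain bond at the sp–sp2 level. Sonogashira coupling of 2 with commercial hept-6-yn-1-ol (C#CCCCCCO; Pd(PPh3)2Cl2, CuI, Et3N, THF, rt) should give 4-(7-hydroxyhept-1-yn-1-yl)phenol F4. Hydrogenation of the alkyne (H2, Pd/C, EtOAc, rt) then gives 4.

Further compounds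
F1 | step 2 | 7-[4-(benzyloxy)phenyl]heptan-1-ol | OCCCCCCCc1ccc(OCc2ccccc2)cc1
F2 | step 2 | 1-(benzyloxy)-4-(7-iodoheptyl)benzene | ICCCCCCCc1ccc(OCc2ccccc2)cc1
F3 | step 2 | 9-[4-(benzyloxy)phenyl]-1-(2,6-dimethoxyphenyl)nonan-1-one | COc1cccc(OC)c1C(=O)CCCCCCCCc1ccc(OCc2ccccc2)cc1
F4 | step 1 | 4-(7-hydroxyhept-1-yn-1-yl)phenol | OCCCCCC#Cc1ccc(O)cc1
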